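**Product ceiling.** Start from L, which stands flat from the first sample: 0.119 M on Wednesday's run, 0.121 M on Saturday's and 0.121 M on Tuesday's, against 0.12 M of Z charged, so take Z as the limiting reagent and these readings as finished flasks, with no slope from which to read an order in E.

| flask | X | Z | E | remark |
|---|---|---|---|---|
| Wednesday's | 0.28 M | 0.12 M | 0.16 mM | run made earlier |
| Saturday's | 0.44 M | 0.12 M | 0.16 mM | run made earlier |
| Tuesday's | 0.20 M | 0.12 M | 0.32 mM | run made earlier |
| flask | 0.20 M | 0.120 M | 0.16 mM |  |

- Wednesday's (time / h: L / %, X / %): 2.50: 43.5, 57.6; 5.00: 42.5, 56.5; 6.00: 43.9, 56.9; 10.0: 43.7, 57.2; 12.0: 43.2, 56.9; 15.0: 42.2, 56.9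
- Saturday's (time / h: L / %, X / %): 2.50: 28.4, 73.3; 5.00: 27.5, 73.0; 6.00: 27.7, 72.8; 10.0: 27.5, 73.3; 12.0: 27.0, 72.6; 15.0: 27.8, 72.8
- Tuesday's (time / h: L / %, X / %): 1.33: 59.6, 39.5; 4.00: 60.4, 39.9; 8.00: 59.6, 39.4; 12.0: 60.2, 40.6; 15.0: 59.7, 40.0

(scatter of a reading: 0.5 percentage points)



1. apparent order in E when 5.0% of the X are converted (percent change of the rate of making L for one percent more E charged)

**Counting turnovers.** Count instead what the flask must do: 62.5 turnovers, the moles of L made per mole of E charged by 5.0% conversion of X, out of the 750 that its Z allows. Tuesday's run, with the same [X] but twice the E, had done 375 turnovers by its first sample at 1.33 h, which averages 282 h⁻¹. Taking that average as a floor for the early rate, my own reckoning puts the asked point in the flask no later than 0.222 h.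

**Next run.** Keep [X] and [Z] as charged, change [E] and nothing else, and at the flask's [E] sample L inside 0.222 h, earlier than 1.33 h, the time at which Tuesday's run, at twice that [E], already reads a plateau. This reckoning gives a sampling window, not an order.

**The result.** The forecast says 1, falling back on “the prior for a simple catalyst”. The flask gives 0.81, and it reaches the asked point at 0.128 h, earlier than the window's end, with L made at 0.0770 M h⁻¹.

    J → E + L (k = 3.70 s⁻¹)
    D ⇌ J (K = 0.410, k = 2.80 s⁻¹)
    Z + E → G (k = 14.0 M⁻¹ s⁻¹)
    2 J ⇌ Q, settled at all times (K = 5.80 × 10⁵ M⁻¹)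
    X + G ⇌ D (K = 6.60 M⁻¹, k = 1.80 M⁻¹ s⁻¹)

**Parked catalyst.** At that point the flask's turnover rate per E charged is 481 h⁻¹, so 62.5 turnovers take about 0.130 h at that rate. Part of the gap below first order is the off-cycle parking of two J as Q: the simulated run without that parking has order 1.0. The same parking also slows the flask: the rate of that simulated run is 1.32 times the actual one, so its 62.5 turnovers take about 0.0984 h at that rate.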